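**Retrosynthetic overview**
1. 14 ⇐ 12 (debromolaurinterol): both C–Br bonds come from one late double bromination, para then ortho to OH.
2. 12 ⇐ 10: the cyclopropane is made last by phenol-directed Simmons–Smith reaction, which sets C1 and C5 from C2.
3. 10 ⇐ 7: a Shapiro reaction with MeI capture turns C=N–NHSO2Ar into C(Me)=CH.
4. 7 ⇐ 5 + 6 (key C–C bond): the ortho carbon of m-cresol adds to azoalkene 6, an enolonium (α-keto cation) equivalent of 2-methylcyclopentanone. This sets the quaternary centre.
5. Ring order: the arene (5) and the cyclopentane (1) are bought; the cyclopropane is the only ring formed (step 5).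

Assumption: (R)-TRIP is written for step 3; which antipode of the acid gives (S)-7 is settled in the first run and the other one is used if needed.

**Route**

Step 1
Reactants: 1 2-methylcyclopentanone (racemic)
Product: 2 2-chloro-2-methylcyclopentanone (racemic)
Conditions: SO2Cl2 (1.05 equiv), CH2Cl2, 0 °C → rt
Reagents that add atoms: sulfuryl chloride, O=S(=O)(Cl)Cl
Why: α-Chlorination of a ketone with sulfuryl chloride goes through the more substituted enol, so chlorine enters at the methyl-bearing carbon; the new centre is racemic and is erased in step 3.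

Step 2
Reactants: 2 2-chloro-2-methylcyclopentanone; 3 2,4,6-tri(propan-2-yl)benzenesulfonohydrazide
Product: 4 N'-[(1E)-2-chloro-2-methylcyclopentylidene]-2,4,6-tri(propan-2-yl)benzenesulfonohydrazide (racemic)
Conditions: THF, cat. HCl, 0 °C, product filtered off and used at once
Reagents that add atoms: none
Why: Sulfonylhydrazone condensation at the cyclopentanone carbonyl under non-basic conditions keeps the tertiary chloride, and the sulfonamide nitrogen sits anti to the quaternary carbon (E), the geometry the Shapiro step needs.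

Step 3
Reactants: 4 α-chloro sulfonylhydrazone; 5 3-methylphenol (m-cresol)
Product: 7 N'-[(1E,2S)-2-(2-hydroxy-4-methylphenyl)-2-methylcyclopentylidene]-2,4,6-tri(propan-2-yl)benzenesulfonohydrazide, via azoalkene 6 (not isolated)
Conditions: Na2CO3 (2 equiv), CH2Cl2, 0 °C, filter; then 5 (3 equiv), (R)-TRIP (10 mol %), 4 Å MS, PhMe, −40 → −20 °C; recrystallise to raise ee
Reagents that add atoms: none
Why: Proposed new method: base-induced 1,4-loss of HCl turns 4 into the planar N-sulfonyl azoalkene 6, an enolonium equivalent, which the chiral phosphoric acid activates at nitrogen while its P=O binds the phenol O–H, so the only unhindered activated position of 5 (ortho to OH, para to Me, the site at which m-cresol is tert-alkylated) attacks the methyl-bearing carbon inside a chiral ion pair and sets the quaternary centre, any O-alkylation being reversible; the closest known reaction types are Brønsted-acid-catalysed asymmetric Friedel–Crafts additions of indoles and naphthols to azoalkenes and the conjugate addition of carbon nucleophiles to in situ N-sulfonyl azoalkenes that builds quaternary α-centres.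

Step 4
Reactants: 7 (S)-aryl sulfonylhydrazone
Product: 10 2-[(1R)-1,2-dimethylcyclopent-2-en-1-yl]-5-methylphenol, via trilithiated hydrazone 8 (not isolated), via vinyllithium phenoxide 9 (not isolated)
Conditions: n-BuLi (3.3 equiv), TMEDA, THF, −78 → 0 °C; MeI (1.5 equiv), −78 → 0 °C; then H2O
Reagents that add atoms: iodomethane, CI
Why: Shapiro reaction: after O–H and N–H deprotonation (which also erases any ring–chain tautomerism of 7) the third equivalent lithiates C5, the only α-CH2 and syn to the sulfonamide anion, loss of sulfinate and N2 gives vinyllithium 9, and MeI methylates carbon much faster than the aggregated lithium phenoxide; the quaternary centre has no acidic hydrogen and is untouched.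

Step 5
Reactants: 10 (R)-cyclopentenyl phenol
Product: 12 2-[(1S,2R,5R)-1,2-dimethylbicyclo[3.1.0]hexan-2-yl]-5-methylphenol (debromolaurinterol), via iodomethylzinc phenoxide 11 (not isolated)
Conditions: Et2Zn (2.5 equiv), CH2I2 (5 equiv), CH2Cl2, 0 °C → rt
Reagents that add atoms: diiodomethane, ICI
Why: Hydroxyl-directed Simmons–Smith (Furukawa) cyclopropanation: the zinc phenoxide holds the carbenoid on the alkene face that carries the aryl group, so CH2 is delivered syn to aryl and sets C1 (S) and C5 (R) from C2 (R).

Step 6
Reactants: 12 debromolaurinterol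
Product: 14 2,4-dibromo-6-[(1S,2R,5R)-1,2-dimethylbicyclo[3.1.0]hexan-2-yl]-3-methylphenol, via laurinterol 13 (not isolated)
Conditions: NBS (2.05 equiv), MeCN, 0 °C → rt, dark
Reagents that add atoms: N-bromosuccinimide, O=C1CCC(=O)N1Br
Why: Electrophilic aromatic bromination: the phenol directs the first bromine para (13) and the second into the remaining ortho position between OH and Me, the only activated sites left, and NBS gives neutral succinimide instead of HBr so the acid-labile aryl cyclopropane survives.

**Compound list**
1 | 2-methylcyclopentanone (racemic) | CC1CCCC1=O | starting material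
2 | 2-chloro-2-methylcyclopentanone (racemic) | CC1(Cl)CCCC1=O | intermediate
3 | 2,4,6-tri(propan-2-yl)benzenesulfonohydrazide | CC(C)c1cc(C(C)C)c(S(=O)(=O)NN)c(C(C)C)c1 | starting material
4 | N'-[(1E)-2-chloro-2-methylcyclopentylidene]-2,4,6-tri(propan-2-yl)benzenesulfonohydrazide (racemic) | CC(C)c1cc(C(C)C)c(S(=O)(=O)N/N=C2\CCCC2(C)Cl)c(C(C)C)c1 | intermediate
5 | 3-methylphenol (m-cresol) | Cc1cccc(O)c1 | starting material
6 | 1-methyl-2-{(E)-[2,4,6-tri(propan-2-yl)phenyl]sulfonyldiazenyl}cyclopent-1-ene (azoalkene) | CC1=C(/N=N/S(=O)(=O)c2c(C(C)C)cc(C(C)C)cc2C(C)C)CCC1 | intermediate (not isolated)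
7 | N'-[(1E,2S)-2-(2-hydroxy-4-methylphenyl)-2-methylcyclopentylidene]-2,4,6-tri(propan-2-yl)benzenesulfonohydrazide | CC(C)c1cc(C(C)C)c(S(=O)(=O)N/N=C2\CCC[C@@]2(C)c3ccc(C)cc3O)c(C(C)C)c1 | intermediate
8 | O,N,C5-trilithio derivative of 7 (trilithiated hydrazone) | CC(C)c1cc(C(C)C)c(S(=O)(=O)N([Li])/N=C2\C([Li])CC[C@@]2(C)c3ccc(C)cc3O[Li])c(C(C)C)c1 | intermediate (not isolated)
9 | lithium 2-[(1R)-2-lithio-1-methylcyclopent-2-en-1-yl]-5-methylphenolate (vinyllithium phenoxide) | Cc1ccc([C@]2(C)CCC=C2[Li])c(O[Li])c1 | intermediate (not isolated)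
10 | 2-[(1R)-1,2-dimethylcyclopent-2-en-1-yl]-5-methylphenol | Cc1ccc([C@]2(C)CCC=C2C)c(O)c1 | intermediate
11 | (iodomethyl)zinc 2-[(1R)-1,2-dimethylcyclopent-2-en-1-yl]-5-methylphenolate | Cc1ccc([C@]2(C)CCC=C2C)c(O[Zn]CI)c1 | intermediate (not isolated)
12 | 2-[(1S,2R,5R)-1,2-dimethylbicyclo[3.1.0]hexan-2-yl]-5-methylphenol (debromolaurinterol; aryl and cyclopropane CH2 on the same face, the two methyls cis) | Cc1ccc([C@]2(C)CC[C@@H]3C[C@@]32C)c(O)c1 | intermediate
13 | 4-bromo-2-[(1S,2R,5R)-1,2-dimethylbicyclo[3.1.0]hexan-2-yl]-5-methylphenol (laurinterol) | Cc1cc(O)c([C@]2(C)CC[C@@H]3C[C@@]32C)cc1Br | intermediate (not isolated)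
14 | 2,4-dibromo-6-[(1S,2R,5R)-1,2-dimethylbicyclo[3.1.0]hexan-2-yl]-3-methylphenol | Cc1c(Br)cc([C@]2(C)CC[C@@H]3C[C@@]32C)c(O)c1Br | target

**Step count**
Total steps: 6. Longest linear sequence: 6 (1 → 14).

**Steps most likely to fail, with fallbacks**

Step 3 (highest risk). Neutral m-cresol is a weak π-nucleophile, azoalkene 6 can tautomerise to the conjugated ene-hydrazone, and the enantioselectivity is unproven. The fallback sets out from 4 and comes back at 7. Azoalkene 6 is generated from 4 as in step 3 and treated in THF at −78 °C with an aryl-metal reagent. This reagent is made from 2-bromo-5-methylphenol F1 by Br/Li exchange with n-BuLi (2.1 equiv) to lithium 2-lithio-5-methylphenolate F2, followed by MgBr2·OEt2 and CuCl (10 mol %). Copper-mediated conjugate arylation of sulfonylazoalkenes is established enolonium chemistry, and the C–Br position fixes the regiochemistry. It gives the racemic hydrazone F3, which is resolved by preparative chiral SFC to return (S)-7.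

Step 4. The trianion may form sluggishly, and the vinyllithium may be protonated by solvent or the phenoxide O-methylated. The fallback sets out from 7 and comes back at 10. Vinyllithium 9 is generated as in step 4 but quenched with 1,2-diiodoethane to give 2-[(1S)-2-iodo-1-methylcyclopent-2-en-1-yl]-5-methylphenol F4. Suzuki–Miyaura methylation with trimethylboroxine (Pd(dppf)Cl2, K2CO3, dioxane/H2O, 90 °C) then gives 10. The C–Me bond is thus made by cross-coupling instead of alkylation, and O-methylation cannot occur.

Step 2. The tertiary α-chloro hydrazone may lose HCl prematurely and be trapped by a second hydrazide. The fallback sets out from 1 (with 3) and comes back at 6, entering step 3 at its second stage. Ketone 1 is condensed with 3 (MeOH, cat. HCl) to N'-[(1E)-2-methylcyclopentylidene]-2,4,6-tri(propan-2-yl)benzenesulfonohydrazide F5. Bromination with phenyltrimethylammonium tribromide (THF, 0 °C) through the more substituted ene-hydrazine gives N'-[(1E)-2-bromo-2-methylcyclopentylidene]-2,4,6-tri(propan-2-yl)benzenesulfonohydrazide F6. This is used crude with Na2CO3 to give azoalkene 6, and step 1 is no longer needed.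

**Further compounds**
F1 | step 3 | 2-bromo-5-methylphenol | Cc1ccc(Br)c(O)c1
F2 | step 3 | lithium 2-lithio-5-methylphenolate | Cc1ccc([Li])c(O[Li])c1
F3 | step 3 | N'-[(1E)-2-(2-hydroxy-4-methylphenyl)-2-methylcyclopentylidene]-2,4,6-tri(propan-2-yl)benzenesulfonohydrazide (racemate) | CC(C)c1cc(C(C)C)c(S(=O)(=O)N/N=C2\CCCC2(C)c3ccc(C)cc3O)c(C(C)C)c1
F4 | step 4 | 2-[(1S)-2-iodo-1-methylcyclopent-2-en-1-yl]-5-methylphenol | Cc1ccc([C@]2(C)CCC=C2I)c(O)c1
F5 | step 2 | N'-[(1E)-2-methylcyclopentylidene]-2,4,6-tri(propan-2-yl)benzenesulfonohydrazide (racemic) | CC(C)c1cc(C(C)C)c(S(=O)(=O)N/N=C2\CCCC2C)c(C(C)C)c1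
F6 | step 2 | N'-[(1E)-2-bromo-2-methylcyclopentylidene]-2,4,6-tri(propan-2-yl)benzenesulfonohydrazide (racemic) | CC(C)c1cc(C(C)C)c(S(=O)(=O)N/N=C2\CCCC2(C)Br)c(C(C)C)c1
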